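The target is a single 25-membered lactone ring (C1 to C24 plus the ring oxygen) whose C2–C24 span is unbranched, unsubstituted and free of stereocentres. The key step exploits exactly this: four adjacent ring methylenes, C5–C8, can be carried as a linear 1,3-diyne and the ring cut at C6–C7 between two alkyne termini. A copper-mediated oxidative alkyne–alkyne coupling at high dilution then forms that bond and the macrocycle in one operation, and hydrogenation erases the unsaturation. The cyclisation substrate is the open-chain ester of hex-5-ynoic acid with octadec-17-yn-1-ol, reached in two steps from a C16 bromo alcohol.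

Key step: step 3

Assumption: ring positions are counted from the lactone carbonyl carbon (C1) round the chain to the oxygen-bearing methylene (C24), and both starting materials are taken as catalogue items.

Step 1
Reactants: 1 16-bromohexadecan-1-ol
Product: 4 octadec-17-yn-1-ol, via lithium 16-bromohexadecan-1-olate 2 (not isolated), via lithium octadec-17-yn-1-olate 3 (not isolated)
Conditions: LiC≡CH·H2NCH2CH2NH2 (3 equiv), DMSO–THF, 5 °C to rt, 1 added slowly; then H2O
Reagents that add atoms: lithium acetylide–ethylenediamine complex LiC≡CH·H2NCH2CH2NH2, [Li+].[C-]#C.NCCN
Why: SN2 alkylation of an acetylide by an unhindered primary bromide in a dipolar aprotic medium, in which one equivalent of the reagent merely stores the hydroxyl as its lithium alkoxide and slow addition of the bromide into excess acetylide lets C-alkylation outpace ether formation or elimination.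

Step 2
Reactants: 4 octadec-17-yn-1-ol; 5 hex-5-ynoic acid
Product: 7 octadec-17-yn-1-yl hex-5-ynoate, via O-acylisourea 6 (not isolated)
Conditions: DCC (1.2 equiv), DMAP (cat.), CH2Cl2, 0 °C to rt
Reagents that add atoms: none
Why: Steglich esterification, in which DCC turns the acid into an O-acylisourea, DMAP relays the acyl group to the unhindered primary alcohol, and the neutral metal-free conditions leave both terminal alkynes untouched.

Step 3
Reactants: 7 octadec-17-yn-1-yl hex-5-ynoate
Product: 9 tetracosa-5,7-diyn-24-olide, via bis(acetatocopper) diacetylide 8 (not isolated)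
Conditions: Cu(OAc)2 (10 equiv), pyridine, 60 °C; 7 added by syringe pump over 12 h (final about 2 mM)
Reagents that add atoms: none
Why: Eglinton coupling, the stoichiometric member of the Glaser family: acetate and pyridine take off the two acetylenic protons as Cu(OAc)2 cuprates C6 and C7, and the pair of divalent copper acetylides, held together in a dinuclear pyridine complex, collapses to the C6–C7 bond while each copper falls to the monovalent state. The closest known reaction type is the high-dilution oxidative cyclisation of α,ω-diynes and diyne esters to macrocyclic 1,3-diynes. The 25-membered ring closes end to end, one chain terminus onto the other, with both triple bonds becoming endocyclic; since no π bond is attacked, exo/endo ring-closure preferences play no part. No stereocentre is formed. The one selectivity required is ring closure over chain-to-chain coupling, and it is secured by feeding the diyne slowly into a large excess of Cu(OAc)2 so that free substrate never accumulates, helped by the fact that the straight C4–C9 segment sits without strain in so large a ring. Chemoselectivity is built in, because only the two sp C–H bonds are acidic enough to be cuprated and the ester is indifferent to Cu(OAc)2 and pyridine.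

Step 4
Reactants: 9 tetracosa-5,7-diyn-24-olide
Product: 10 24-tetracosanolide (oxacyclopentacosan-2-one)
Conditions: H2 (1 atm), 10% Pd/C, EtOAc, rt
Reagents that add atoms: none
Why: Heterogeneous catalytic hydrogenation, in which the unhindered conjugated diyne takes up four equivalents of H2 to become the C5–C8 tetramethylene unit while the lactone C–O bonds, at no stage allylic or benzylic, are not hydrogenolysed and no stereocentre arises.

Compound list
1 | 16-bromohexadecan-1-ol | OCCCCCCCCCCCCCCCCBr | starting material
2 | lithium 16-bromohexadecan-1-olate | [Li+].[O-]CCCCCCCCCCCCCCCCBr | intermediate (not isolated)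
3 | lithium octadec-17-yn-1-olate | [Li+].[O-]CCCCCCCCCCCCCCCCC#C | intermediate (not isolated)
4 | octadec-17-yn-1-ol | OCCCCCCCCCCCCCCCCC#C | intermediate
5 | hex-5-ynoic acid | C#CCCCC(=O)O | starting material
6 | N,N'-dicyclohexyl-O-(hex-5-ynoyl)isourea (O-acylisourea) | C#CCCCC(=O)OC(=NC1CCCCC1)NC1CCCCC1 | intermediate (not isolated)
7 | octadec-17-yn-1-yl hex-5-ynoate | C#CCCCC(=O)OCCCCCCCCCCCCCCCCC#C | intermediate
8 | bis(acetatocopper) diacetylide of 7, AcOCuC≡C(CH2)3CO2(CH2)16C≡CCuOAc, divalent copper on each alkyne terminus, pyridine ligands not drawn | CC(=O)O[Cu]C#CCCCC(=O)OCCCCCCCCCCCCCCCCC#C[Cu]OC(C)=O | intermediate (not isolated)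
9 | tetracosa-5,7-diyn-24-olide (oxacyclopentacosa-6,8-diyn-2-one) | O=C1CCCC#CC#CCCCCCCCCCCCCCCCCO1 | intermediate
10 | 24-tetracosanolide (oxacyclopentacosan-2-one) | O=C1CCCCCCCCCCCCCCCCCCCCCCCO1 | target

Total step count: 4
Longest linear sequence: 4 steps (1 → 4 → 7 → 9 → 10); acid 5 enters at step 2 as bought.

Steps most likely to fail

Step 3. What may go wrong: coupling between different chains outruns ring closure, so linear and cyclic oligomers form instead of the monomeric ring. The fallback sets out from 4 (with 5) and comes back at 9. It makes the C6–C7 bond between two separate molecules, where oligomerisation cannot occur, and closes the ring at the ester instead.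
- Alkynol 4 is brominated at the alkyne terminus (NBS, cat. AgNO3, acetone, rt) to 18-bromooctadec-17-yn-1-ol F1.
- Cadiot–Chodkiewicz heterocoupling of this bromoalkyne with acid 5 (cat. CuCl, NH2OH·HCl, aqueous n-BuNH2, MeOH–THF, 0 °C to rt) should give 24-hydroxytetracosa-5,7-diynoic acid F2.
- Yamaguchi macrolactonisation (2,4,6-trichlorobenzoyl chloride, Et3N, THF, then slow addition to DMAP in hot toluene) proceeds by way of the 24-hydroxytetracosa-5,7-diynoic 2,4,6-trichlorobenzoic anhydride F3. It should close the same 25-membered ring to 9, which enters step 4 unchanged.

Step 1. What may go wrong: the lithium alkoxide of the free hydroxyl competes with acetylide for the bromide (ether formation between chains), or acetylide acts as a base (elimination), so bromide is consumed without C–C bond formation. The fallback sets out from 1 and comes back at 4. It masks the hydroxyl so that no alkoxide exists during the substitution.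
- 1 is converted (3,4-dihydro-2H-pyran, PPTS, CH2Cl2) into 2-[(16-bromohexadecyl)oxy]oxane F4.
- The bromide is displaced by LiC≡CH·H2NCH2CH2NH2 in DMSO to give 2-(octadec-17-yn-1-yloxy)oxane F5.
- Methanolysis (PPTS, MeOH, 50 °C) releases 4.
- Both ethers are racemic at the acetal carbon, which is of no consequence.

Step 2. What may go wrong: oxygen-to-nitrogen acyl shift in the activated acid gives an unreactive N-acylurea faster than acyl transfer, leaving alcohol unesterified and a waxy ester that is hard to free from urea. The fallback sets out from 4 (with 5) and comes back at 7. It forms the ester C–O bond from the alkyl side instead of the acyl side.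
- 4 is converted (MsCl, Et3N, CH2Cl2, 0 °C) into octadec-17-yn-1-yl methanesulfonate F6.
- The sulfonate is displaced in DMF at 50 °C by caesium hex-5-ynoate F7, formed in the flask from 5 and Cs2CO3, to give 7.

Further compounds
F1 | step 3 | 18-bromooctadec-17-yn-1-ol | OCCCCCCCCCCCCCCCCC#CBr
F2 | step 3 | 24-hydroxytetracosa-5,7-diynoic acid | OC(=O)CCCC#CC#CCCCCCCCCCCCCCCCCO
F3 | step 3 | 24-hydroxytetracosa-5,7-diynoic 2,4,6-trichlorobenzoic anhydride | O=C(OC(=O)c1c(Cl)cc(Cl)cc1Cl)CCCC#CC#CCCCCCCCCCCCCCCCCO
F4 | step 1 | 2-[(16-bromohexadecyl)oxy]oxane (racemic) | BrCCCCCCCCCCCCCCCCOC1CCCCO1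
F5 | step 1 | 2-(octadec-17-yn-1-yloxy)oxane (racemic) | C#CCCCCCCCCCCCCCCCCOC1CCCCO1
F6 | step 2 | octadec-17-yn-1-yl methanesulfonate | CS(=O)(=O)OCCCCCCCCCCCCCCCCC#C
F7 | step 2 | caesium hex-5-ynoate | C#CCCCC(=O)[O-].[Cs+]
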